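**Retrosynthetic overview**

1. Feature: in the oxane (O1, C2 bearing phenol ring C, C3 bearing the cinnamyl arm, C4, C5 bearing carbinol C7 with ring B, C6) the C2 aryl group, the C3 chain and the C5 arm all stand on one face. The cis C2/C3 pair is what an endo aldehyde/(E)-diene cycloaddition leaves, and the C5 arm is what hydrogen delivery to the opposite face leaves.
2. Late stage: the aryl pivalates and the C7 silyl ether come off last. The styrene (ring A) comes from a Julia–Kocienski olefination of a sulfone on the C3 arm, C6 becomes CH2 by silane reduction of a methyl acetal, and C5–H comes from hydrogenation of C4=C5.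
3. Key disconnection: C2–C3 and O1–C6, by a catalytic asymmetric oxa-Diels–Alder reaction of 4-formylphenyl pivalate 2 with 1-methoxydiene 17. This is the only ring formed; the three benzene rings are bought.
4. Diene 17: C5=C6 by Wittig methoxymethylenation of an enone; C4–C5 by Weinreb ketone synthesis from the amide of (S)-4-hydroxymandelic acid (source of C7) and an (E)-alkenyllithium from 3-butyn-1-ol.
5. Rings A and C both come from 4-hydroxybenzaldehyde (as 2), ring B from the mandelic acid.

Key step: step 9

Remark on the chemistry: (S)-4-hydroxymandelic acid is taken as purchasable enantiopure material (it is also obtainable by classical resolution of the inexpensive racemate).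

Abbreviations: TBS = tert-butyldimethylsilyl, PMB = 4-methoxybenzyl, Piv = pivaloyl, PT = 1-phenyl-1H-tetrazol-5-yl. Atom labels O1 and C2–C7 are those of the oxane of the target.

**Route**

Step 1
Reactants: 1 4-hydroxybenzaldehyde
Product: 2 4-formylphenyl pivalate
Conditions: PivCl, Et3N, DMAP (cat.), CH2Cl2, 0 °C → rt
Reagents that add atoms: pivaloyl chloride, CC(C)(C)C(=O)Cl
Why: DMAP-catalysed esterification of the phenol is fast and leaves the aldehyde untouched; no stereocentre is formed.

Step 2
Reactants: 3 (S)-4-hydroxymandelic acid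
Product: 4 (2S)-2-hydroxy-2-(4-hydroxyphenyl)-N-methoxy-N-methylacetamide
Conditions: MeNHOMe·HCl, EDC·HCl, HOBt, N-methylmorpholine, CH2Cl2/DMF, 0 °C → rt
Reagents that add atoms: N,O-dimethylhydroxylamine hydrochloride, CNOC.Cl
Why: Carbodiimide/HOBt amide coupling of an unprotected α-hydroxy acid is routine because the hydroxyl groups are far poorer nucleophiles than the hydroxylamine and any aryl ester formed is aminolysed, and C7 is safe since an α-hydroxy acid cannot racemise through an azlactone.

Step 3
Reactants: 4 (2S)-2-hydroxy-2-(4-hydroxyphenyl)-N-methoxy-N-methylacetamide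
Product: 5 (2S)-2-(TBS-oxy)-2-[4-(TBS-oxy)phenyl]-N-methoxy-N-methylacetamide
Conditions: TBSCl (2.5 equiv), imidazole, DMF, rt → 40 °C
Reagents that add atoms: tert-butyldimethylsilyl chloride, CC(C)(C)[Si](C)(C)Cl
Why: Silyl ether formation protects both hydroxyls in one operation as groups inert to the organolithium and ylide steps (an aryl pivalate would not survive them), and the C7–O bond is not broken.

Step 4
Reactants: 6 3-butyn-1-ol
Product: 7 4-(4-methoxybenzyloxy)but-1-yne
Conditions: NaH, PMBCl, Bu4NI (cat.), THF/DMF, 0 °C → rt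
Reagents that add atoms: 4-methoxybenzyl chloride, COc1ccc(CCl)cc1
Why: Williamson etherification of the alkoxide, which forms selectively because the alcohol is far more acidic than the alkyne C–H.

Step 5
Reactants: 7 4-(4-methoxybenzyloxy)but-1-yne
Product: 9 (E)-1-iodo-4-(4-methoxybenzyloxy)but-1-ene, via alkenylzirconocene chloride 8 (not isolated)
Conditions: Cp2Zr(H)Cl, THF, rt; then I2, 0 °C
Reagents that add atoms: iodine, II
Why: Hydrozirconation of a terminal alkyne is a syn, anti-Markovnikov addition and iodinolysis of the C–Zr bond proceeds with retention, so the (E)-iodide results.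

Step 6
Reactants: 9 (E)-1-iodo-4-(4-methoxybenzyloxy)but-1-ene; 5 (2S)-2-(TBS-oxy)-2-[4-(TBS-oxy)phenyl]-N-methoxy-N-methylacetamide
Product: 12 (1S,3E)-1-(TBS-oxy)-1-[4-(TBS-oxy)phenyl]-6-(PMB-oxy)hex-3-en-2-one, via alkenyllithium 10 (not isolated), via tetrahedral lithium adduct 11 (not isolated)
Conditions: t-BuLi (2.1 equiv), Et2O, −78 °C; then 5 in THF, −78 °C; AcOH, −78 °C → rt
Reagents that add atoms: none
Why: Iodine–lithium exchange is stereoretentive and the Weinreb ketone synthesis stops at the chelated tetrahedral adduct, so the α-silyloxy ketone is released only on cold acidic quench and C7 never meets base as a ketone.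

Step 7
Reactants: 12 (1S,3E)-1-(TBS-oxy)-1-[4-(TBS-oxy)phenyl]-6-(PMB-oxy)hex-3-en-2-one; 13 (methoxymethyl)triphenylphosphonium chloride
Product: 15 (1Z,3E)-1-methoxy-2-[(S)-(TBS-oxy)(4-TBS-oxyphenyl)methyl]-6-(PMB-oxy)hexa-1,3-diene (OMe cis to C7), via methoxymethylene ylide 14 (not isolated)
Conditions: 13, KN(SiMe3)2 (slight excess over 13), THF, 0 °C; then 12, −78 → −20 °C
Reagents that add atoms: (methoxymethyl)triphenylphosphonium chloride 13, COC[P+](c1ccccc1)(c1ccccc1)c1ccccc1.[Cl-]
Why: Wittig methoxymethylenation of the ketone, in which the α-silyloxy carbon should steer the ylide substituent to its own side (the cis-directing effect of an α-alkoxy group in ketone olefinations with non-stabilised ylides), putting OMe cis to C7 and trans to C4, while cold addition to a salt-free ylide should outrun proton transfer from C7.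

Step 8
Reactants: 15 (1Z,3E)-1-methoxy-2-[(S)-(TBS-oxy)(4-TBS-oxyphenyl)methyl]-6-(PMB-oxy)hexa-1,3-diene
Product: 17 4-[(S)-(TBS-oxy)[(1Z,3E)-1-methoxy-6-(PMB-oxy)hexa-1,3-dien-2-yl]methyl]phenyl pivalate, via tetrabutylammonium phenoxide 16 (not isolated)
Conditions: Bu4NF (1.05 equiv), THF, −20 °C; then Et3N, PivCl, −20 → 0 °C
Reagents that add atoms: pivaloyl chloride, CC(C)(C)C(=O)Cl
Why: Fluoride cleaves the aryl silyl ether far faster than the hindered secondary alkyl one, and acylation of the phenoxide in the same flask puts the electron-poor ester on ring B before any Lewis acid is met.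

Step 9
Reactants: 17 4-[(S)-(TBS-oxy)[(1Z,3E)-1-methoxy-6-(PMB-oxy)hexa-1,3-dien-2-yl]methyl]phenyl pivalate; 2 4-formylphenyl pivalate
Product: 18 all-cis (2R,3S,6S)-6-methoxy-3-[2-(PMB-oxy)ethyl]-2-(4-pivaloyloxyphenyl)-5-[(S)-(TBS-oxy)(4-pivaloyloxyphenyl)methyl]-3,6-dihydro-2H-pyran
Conditions: [CrCl(C27H29NO2)] (5 mol %; trivalent chromium chloride complex of the Schiff base of 3-(1-adamantyl)-5-methylsalicylaldehyde with (1R,2S)-1-amino-2-indanol), powdered 4 Å molecular sieves, 2 (2 equiv), minimal TBME, rt
Reagents that add atoms: none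
Why: The trivalent chromium centre binds the formyl oxygen anti to the aryl group and the diene adds through a concerted, asynchronous [4+2] transition state in which C2–C3 bonding runs ahead of O1–C6 bonding; the closest known reaction type is the chromium Schiff-base catalysed endo oxa-Diels–Alder reaction of 1-alkoxy-1,3-dienes with aldehydes. The dihydropyran ring closes by suprafacial cycloaddition, not by an ionic 6-endo or 6-exo closure, so no chair with an equatorial aryl group is imposed. C2 is set by the catalyst, which with the (1R,2S)-ligand is expected, by analogy with its sense toward 1-methoxybutadiene, to open the Re face of the aldehyde (the antipodal ligand is the remedy should the sense be opposite). C3 and C6 follow from the endo orientation of the aryl group together with the (3E) geometry and the outward methoxy group of 17, which put chain, methoxy and aryl on one face; C7 enters unchanged and, insulated from both forming bonds by C5, should only modulate the catalyst's facial preference. The step needs endo and aldehyde-face selectivity (catalyst), an s-cis diene with no inward substituent (geometry of 17) and survival of the vinylogous silyl acetal at C7, which the weakly Lewis acidic complex, the sieves and the electron-poor pivaloyloxyphenyl rings should secure.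

Step 10
Reactants: 18 all-cis 6-methoxy-3,6-dihydro-2H-pyran cycloadduct
Product: 19 all-cis 6-methoxytetrahydropyran (C2 aryl, C3 chain, C5 arm and C6 OMe on one face; C7 unchanged)
Conditions: H2 (1–3 atm), Rh/Al2O3 (5 %), EtOAc, rt
Reagents that add atoms: none
Why: Heterogeneous hydrogenation should deliver both hydrogens to the face of C4=C5 opposite the C2 aryl group, the C3 chain and the C6 methoxy group, which sets C5 with its arm cis to the C3 chain, and rhodium on alumina is chosen for its low tendency to hydrogenolyse allylic or benzylic C–O bonds and PMB ethers.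

Step 11
Reactants: 19 all-cis 6-methoxytetrahydropyran
Product: 20 2,3,5-all-cis tetrahydropyran with C6 as CH2 (PMB ether, C7 TBS ether, two pivalates)
Conditions: Et3SiH (3 equiv), Me3SiOTf (0.2 equiv), CH2Cl2, −78 °C
Reagents that add atoms: none
Why: Silane reduction of an acetal (ionisation to the cyclic oxocarbenium ion, then hydride transfer) replaces OMe by H at a carbon that becomes a methylene group, and the pivaloyloxyphenyl rings should keep the benzylic C2–O and C7–O bonds from ionising at −78 °C.

Step 12
Reactants: 20 2,3,5-all-cis tetrahydropyran PMB ether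
Product: 21 primary alcohol (2-hydroxyethyl arm on C3)
Conditions: DDQ, CH2Cl2/pH 7 buffer, 0 °C
Reagents that add atoms: none
Why: Oxidative PMB cleavage by DDQ (hydride abstraction, then hydrolysis) is selective because the other benzylic positions carry electron-poor acyloxyphenyl rings.

Step 13
Reactants: 21 primary alcohol
Product: 22 PT sulfide (2-(PT-thio)ethyl arm on C3)
Conditions: 1-phenyl-1H-tetrazole-5-thiol, PPh3, DIAD, THF, 0 °C → rt
Reagents that add atoms: 1-phenyl-1H-tetrazole-5-thiol, Sc1nnnn1-c1ccccc1
Why: Mitsunobu thioetherification of a primary alcohol with the acidic tetrazole thiol (SN2 at CH2); no stereocentre is involved.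

Step 14
Reactants: 22 PT sulfide
Product: 23 PT sulfone
Conditions: H2O2 (30 %), (NH4)6Mo7O24·4H2O (cat.), EtOH, 0 °C → rt
Reagents that add atoms: hydrogen peroxide, OO
Why: Peroxomolybdate-catalysed oxidation of the sulfide to the sulfone; 22 has no alkene or other oxidisable group.

Step 15
Reactants: 23 PT sulfone; 2 4-formylphenyl pivalate
Product: 25 (E)-styrene tris-pivalate with C7 TBS ether, via potassium sulfonyl carbanion 24 (not isolated)
Conditions: KN(SiMe3)2 (1.1 equiv), DME, −60 °C; then 2 (1.3 equiv), −60 °C → rt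
Reagents that add atoms: none
Why: Julia–Kocienski olefination (carbanion addition to the non-enolisable aryl aldehyde, Smiles rearrangement, loss of SO2 and the tetrazololate) should give the conjugated (E)-alkene, and the hindered pivalates should not be attacked by the bulky amide base at low temperature.

Step 16
Reactants: 25 (E)-styrene tris-pivalate with C7 TBS ether
Product: 26 C7 carbinol tris-pivalate
Conditions: Bu4NF, AcOH (1:1), THF, rt
Reagents that add atoms: none
Why: Fluoride-mediated cleavage of the last silyl ether, buffered with acetic acid so that the aryl pivalates are not exposed to free alkoxide, and C7 keeps its configuration because the C–O bond is not broken.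

Step 17
Reactants: 26 C7 carbinol tris-pivalate
Product: 27 4-[(E)-3-[(2R,3S,5R)-2-(4-hydroxyphenyl)-5-[(R)-hydroxy(4-hydroxyphenyl)methyl]oxan-3-yl]prop-1-en-1-yl]phenol (target)
Conditions: i-Bu2AlH (10 equiv), CH2Cl2, −78 → 0 °C; aq. KNaC4H4O6
Reagents that add atoms: none
Why: Reductive cleavage of the three aryl pivalates by hydride (ester reduction) is irreversible and non-basic, so the free 4-hydroxybenzylic ether at C2 and carbinol at C7 are never held under equilibrating conditions that could open them through quinone methides.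

**Compound list**

1 | 4-hydroxybenzaldehyde | O=Cc1ccc(O)cc1 | starting material
2 | 4-formylphenyl pivalate | CC(C)(C)C(=O)Oc1ccc(C=O)cc1 | intermediate
3 | (S)-4-hydroxymandelic acid | OC(=O)[C@@H](O)c1ccc(O)cc1 | starting material
4 | (2S)-2-hydroxy-2-(4-hydroxyphenyl)-N-methoxy-N-methylacetamide | CON(C)C(=O)[C@@H](O)c1ccc(O)cc1 | intermediate
5 | (2S)-2-(TBS-oxy)-2-[4-(TBS-oxy)phenyl]-N-methoxy-N-methylacetamide | CON(C)C(=O)[C@@H](O[Si](C)(C)C(C)(C)C)c1ccc(O[Si](C)(C)C(C)(C)C)cc1 | intermediate
6 | 3-butyn-1-ol | C#CCCO | starting material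
7 | 4-(4-methoxybenzyloxy)but-1-yne | C#CCCOCc1ccc(OC)cc1 | intermediate
8 | (E)-alkenylzirconocene chloride (not isolated; cyclopentadienyl rings drawn σ-bonded) | COc1ccc(COCC/C=C/[Zr](Cl)(C2C=CC=C2)C2C=CC=C2)cc1 | intermediate
9 | (E)-1-iodo-4-(4-methoxybenzyloxy)but-1-ene | COc1ccc(COCC/C=C/I)cc1 | intermediate
10 | (E)-alkenyllithium (not isolated) | [Li]/C=C/CCOCc1ccc(OC)cc1 | intermediate
11 | tetrahedral lithium adduct of 10 with 5 (not isolated) | CON(C)C(O[Li])(/C=C/CCOCc1ccc(OC)cc1)[C@@H](O[Si](C)(C)C(C)(C)C)c1ccc(O[Si](C)(C)C(C)(C)C)cc1 | intermediate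
12 | (1S,3E)-1-(TBS-oxy)-1-[4-(TBS-oxy)phenyl]-6-(PMB-oxy)hex-3-en-2-one | COc1ccc(COCC/C=C/C(=O)[C@@H](O[Si](C)(C)C(C)(C)C)c2ccc(O[Si](C)(C)C(C)(C)C)cc2)cc1 | intermediate
13 | (methoxymethyl)triphenylphosphonium chloride | COC[P+](c1ccccc1)(c1ccccc1)c1ccccc1.[Cl-] | starting material
14 | (methoxymethylene)triphenylphosphorane (not isolated) | COC=P(c1ccccc1)(c1ccccc1)c1ccccc1 | intermediate
15 | (1Z,3E)-1-methoxy-2-[(S)-(TBS-oxy)(4-TBS-oxyphenyl)methyl]-6-(PMB-oxy)hexa-1,3-diene | CO/C=C(\[C@@H](O[Si](C)(C)C(C)(C)C)c1ccc(O[Si](C)(C)C(C)(C)C)cc1)/C=C/CCOCc1ccc(OC)cc1 | intermediate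
16 | tetrabutylammonium phenoxide of the diene (not isolated) | CO/C=C(\[C@@H](O[Si](C)(C)C(C)(C)C)c1ccc([O-])cc1)/C=C/CCOCc1ccc(OC)cc1.CCCC[N+](CCCC)(CCCC)CCCC | intermediate
17 | 4-[(S)-(TBS-oxy)[(1Z,3E)-1-methoxy-6-(PMB-oxy)hexa-1,3-dien-2-yl]methyl]phenyl pivalate (key-step precursor) | CO/C=C(\[C@@H](O[Si](C)(C)C(C)(C)C)c1ccc(OC(=O)C(C)(C)C)cc1)/C=C/CCOCc1ccc(OC)cc1 | intermediate
18 | all-cis (2R,3S,6S)-6-methoxy-3,6-dihydro-2H-pyran cycloadduct (key-step product) | COc1ccc(COCC[C@H]2C=C([C@@H](O[Si](C)(C)C(C)(C)C)c3ccc(OC(=O)C(C)(C)C)cc3)[C@@H](OC)O[C@H]2c2ccc(OC(=O)C(C)(C)C)cc2)cc1 | intermediate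
19 | all-cis 6-methoxytetrahydropyran | COc1ccc(COCC[C@H]2C[C@@H]([C@@H](O[Si](C)(C)C(C)(C)C)c3ccc(OC(=O)C(C)(C)C)cc3)[C@@H](OC)O[C@H]2c2ccc(OC(=O)C(C)(C)C)cc2)cc1 | intermediate
20 | 2,3,5-all-cis tetrahydropyran PMB ether | COc1ccc(COCC[C@H]2C[C@@H]([C@@H](O[Si](C)(C)C(C)(C)C)c3ccc(OC(=O)C(C)(C)C)cc3)CO[C@H]2c2ccc(OC(=O)C(C)(C)C)cc2)cc1 | intermediate
21 | primary alcohol (2-hydroxyethyl arm on C3) | OCC[C@H]1C[C@@H]([C@@H](O[Si](C)(C)C(C)(C)C)c2ccc(OC(=O)C(C)(C)C)cc2)CO[C@H]1c1ccc(OC(=O)C(C)(C)C)cc1 | intermediate
22 | PT sulfide | S(CC[C@H]1C[C@@H]([C@@H](O[Si](C)(C)C(C)(C)C)c2ccc(OC(=O)C(C)(C)C)cc2)CO[C@H]1c1ccc(OC(=O)C(C)(C)C)cc1)c1nnnn1-c1ccccc1 | intermediate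
23 | PT sulfone | O=S(=O)(CC[C@H]1C[C@@H]([C@@H](O[Si](C)(C)C(C)(C)C)c2ccc(OC(=O)C(C)(C)C)cc2)CO[C@H]1c1ccc(OC(=O)C(C)(C)C)cc1)c1nnnn1-c1ccccc1 | intermediate
24 | potassium sulfonyl carbanion (not isolated) | [K+].O=S(=O)([CH-]C[C@H]1C[C@@H]([C@@H](O[Si](C)(C)C(C)(C)C)c2ccc(OC(=O)C(C)(C)C)cc2)CO[C@H]1c1ccc(OC(=O)C(C)(C)C)cc1)c1nnnn1-c1ccccc1 | intermediate
25 | (E)-styrene tris-pivalate with C7 TBS ether | CC(C)(C)C(=O)Oc1ccc(/C=C/C[C@H]2C[C@@H]([C@@H](O[Si](C)(C)C(C)(C)C)c3ccc(OC(=O)C(C)(C)C)cc3)CO[C@H]2c2ccc(OC(=O)C(C)(C)C)cc2)cc1 | intermediate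
26 | C7 carbinol tris-pivalate | CC(C)(C)C(=O)Oc1ccc(/C=C/C[C@H]2C[C@@H]([C@@H](O)c3ccc(OC(=O)C(C)(C)C)cc3)CO[C@H]2c2ccc(OC(=O)C(C)(C)C)cc2)cc1 | intermediate
27 | 4-[(E)-3-[(2R,3S,5R)-2-(4-hydroxyphenyl)-5-[(R)-hydroxy(4-hydroxyphenyl)methyl]oxan-3-yl]prop-1-en-1-yl]phenol | Oc1ccc(/C=C/C[C@H]2C[C@@H]([C@@H](O)c3ccc(O)cc3)CO[C@H]2c2ccc(O)cc2)cc1 | target

**Step count and risks**

Total step count: 17. Longest linear sequence: 14 steps (3 → 4 → 5 → 12 → 15 → 17 → 18 → … → 27; the branch from 6 is equally long).

Steps most likely to fail: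

(a) Step 9. The cycloaddition of a 2,4-disubstituted 1-methoxydiene with an aryl aldehyde may be slow, so that the diene ionises at C7 or hydrolyses before it reacts; endo and facial control may also erode under double diastereoselection. Any isomer of 17 with an inward methoxy group, and any material of eroded configuration at C7, should end as unreacted diene or as a separable diastereomer here. Fallback (a more electrophilic dienophile, then ester exchange), setting out from 1 and 17 and returning at 18: 1 is converted with Tf2O/pyridine into 4-formylphenyl trifluoromethanesulfonate F1. The same chromium complex unites F1 with 17 to give the triflate-bearing cycloadduct F2. Aqueous Et4NOH in dioxane at rt cleaves the aryl triflate and the ring B pivalate to give the bisphenol cycloadduct F3. PivCl/Et3N/DMAP then gives 18.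

(b) Step 7. Proton transfer from C7 to the ylide would erode the configuration at C7, and the enol ether may form as a mixture of geometric isomers. The slight excess of base is meant to keep any enolised ketone out of the olefination, so that the diene formed keeps its configuration. Fallback (stepwise Horner–Wittig olefination), setting out from 12 and returning at 15: (methoxymethyl)diphenylphosphine oxide is lithiated with LiN(i-Pr)2 and added to 12 at −78 °C, where addition should outrun enolisation, to give the β-hydroxy phosphine oxides F4. These diastereomers are separated on silica. The set whose stereospecific syn elimination (KH, THF) places OMe cis to C7 is carried to 15.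

(c) Step 10. Hydrogenolysis of the allylic C6–O and C7–O bonds or of the PMB ether on the metal surface may compete with slow saturation of the hindered trisubstituted alkene.

**Further compounds**

F1 | step 9 | 4-formylphenyl trifluoromethanesulfonate | O=Cc1ccc(OS(=O)(=O)C(F)(F)F)cc1
F2 | step 9 | all-cis cycloadduct carrying a triflate on ring C | COc1ccc(COCC[C@H]2C=C([C@@H](O[Si](C)(C)C(C)(C)C)c3ccc(OC(=O)C(C)(C)C)cc3)[C@@H](OC)O[C@H]2c2ccc(OS(=O)(=O)C(F)(F)F)cc2)cc1
F3 | step 9 | all-cis cycloadduct with free phenols on rings B and C | COc1ccc(COCC[C@H]2C=C([C@@H](O[Si](C)(C)C(C)(C)C)c3ccc(O)cc3)[C@@H](OC)O[C@H]2c2ccc(O)cc2)cc1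
F4 | step 7 | β-hydroxy phosphine oxide adducts of 12 (diastereomers at the two new centres) | COC(P(=O)(c1ccccc1)c1ccccc1)C(O)(/C=C/CCOCc1ccc(OC)cc1)[C@@H](O[Si](C)(C)C(C)(C)C)c1ccc(O[Si](C)(C)C(C)(C)C)cc1
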